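**Retrosynthetic overview**
- Target ⇐ dehydration and desilylation of a tertiary-carbinol aryl ketone ⇐ aryllithium opening of a fully substituted γ,γ-dimethyl-γ-butyrolactone. The lactone C=O becomes the aryl ketone and its CMe2–O becomes the isopropenyl group.
- Quaternary centre ⇐ two lactone-enolate alkylations (prenyl, then methyl), each anti to the β side chain; side-chain prenyl ⇐ aldehyde (Wittig) ⇐ enecarbamate hydrolysis.
- Key disconnection: the bond between the two CH stereocentres (a 1,6-dioxygenated, dissonant pattern) ⇐ sparteine-complexed lithiated N-Boc-N-aryl allylamine (chiral β-formyl carbanion, a homoenolate equivalent) + 5,5-dimethylfuran-2(5H)-one, with the enolate prenylated in the same flask.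
- Allylamine ⇐ N-allyl carbamate + 2-methylhexa-1,5-diene by cross-metathesis.
- Rings: none is built. The lactone ring is bought, used as stereochemical template and opened in step 7; the arene is bought.

The sparteine enantiomer that directs attack to the Si face of C3 of the allyl unit (as drawn for 8) is chosen by trial.

Labels: target C1 = C=O, C2 = quaternary carbon, C3 = CH(isopropenyl), C4 = CH(prenyl). Lactones are numbered as oxolan-2-ones.

**Step 1**
Reactants: 1 tert-butyl (4-methoxyphenyl)carbamate; 2 3-bromoprop-1-ene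
Product: 3 tert-butyl (4-methoxyphenyl)(prop-2-en-1-yl)carbamate
Conditions: NaH, DMF, 0 °C → rt
Reagents that add atoms: none
Why: The sodium carbamate anion displaces bromide from the allyl halide (SN2 N-alkylation) and no stereocentre is formed.

**Step 2**
Reactants: 3 tert-butyl (4-methoxyphenyl)(prop-2-en-1-yl)carbamate; 4 2-methylhexa-1,5-diene
Product: 5 tert-butyl (4-methoxyphenyl)[(2E)-6-methylhepta-2,6-dien-1-yl]carbamate
Conditions: second-generation Hoveyda–Grubbs catalyst RuCl2(H2IMes)(=CH-C6H4-2-O-i-Pr) (3 mol %), 4 (4 equiv), CH2Cl2, 40 °C; AgNO3-impregnated silica chromatography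
Reagents that add atoms: none
Why: Olefin cross-metathesis in which only the monosubstituted alkene of 4 reacts (the 1,1-disubstituted end is too hindered) and pairs with the allyl carbamate with loss of ethene to give mainly the E alkene, the minor Z isomer being removed on AgNO3–silica.

**Step 3 (key step)**
Reactants: 5 tert-butyl (4-methoxyphenyl)[(2E)-6-methylhepta-2,6-dien-1-yl]carbamate; 6 5,5-dimethylfuran-2(5H)-one; 7 1-bromo-3-methylbut-2-ene
Product: 10 (3R,4R)-4-[(1Z,3S)-1-{(tert-butoxycarbonyl)(4-methoxyphenyl)amino}-6-methylhepta-1,6-dien-3-yl]-5,5-dimethyl-3-(3-methylbut-2-en-1-yl)oxolan-2-one, via allyllithium sparteine complex 8 (not isolated), via lithium enolate of the Michael adduct 9 (not isolated)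
Conditions: n-BuLi (1.1 equiv), sparteine (1.2 equiv; the enantiomer that gives 10 via (1S)-8), toluene, −78 °C, 1 h; then 6, −78 °C, 3 h; then 7 (3 equiv), THF/DMPU, −78 → −30 °C
Reagents that add atoms: none
Why: Sparteine-mediated asymmetric lithiation of the N-Boc-N-aryl allylamine gives a configurationally stable allyllithium (a chiral homoenolate equivalent) whose γ-carbon adds 1,4 to the butenolide anti to lithium (anti-SE2′ Michael addition), the sparteine-bound face setting target C4 and an open transition state (amino-allyl arm anti to the CMe2 carbon, alkyl chain next to the lactone β-hydrogen, unlike topicity) setting target C3, after which the lithium enolate is prenylated anti to the new side chain (tandem conjugate addition–enolate alkylation), the acceptor having no γ-hydrogen that the base could remove.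

**Step 4**
Reactants: 10 (3R,4R)-4-[(1Z,3S)-1-{(tert-butoxycarbonyl)(4-methoxyphenyl)amino}-6-methylhepta-1,6-dien-3-yl]-5,5-dimethyl-3-(3-methylbut-2-en-1-yl)oxolan-2-one
Product: 12 (3S,4R)-4-[(1Z,3S)-1-{(tert-butoxycarbonyl)(4-methoxyphenyl)amino}-6-methylhepta-1,6-dien-3-yl]-3,5,5-trimethyl-3-(3-methylbut-2-en-1-yl)oxolan-2-one, via tetrasubstituted lithium lactone enolate 11 (not isolated)
Conditions: LiN(i-Pr)2 (1.3 equiv), THF, −78 °C; then MeI, DMPU, −78 → −40 °C
Reagents that add atoms: iodomethane, CI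
Why: Trans-selective lactone enolate alkylation in which iodomethane enters anti to the bulky C4 substituent, so methyl ends trans and prenyl cis to the side chain, which sets the quaternary centre (target C2) as S.

**Step 5**
Reactants: 12 (3S,4R)-4-[(1Z,3S)-1-{(tert-butoxycarbonyl)(4-methoxyphenyl)amino}-6-methylhepta-1,6-dien-3-yl]-3,5,5-trimethyl-3-(3-methylbut-2-en-1-yl)oxolan-2-one
Product: 13 (3S,4R)-3,5,5-trimethyl-4-[(3S)-6-methyl-1-oxohept-6-en-3-yl]-3-(3-methylbut-2-en-1-yl)oxolan-2-one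
Conditions: 1 M aq HCl, THF, 0 °C → rt
Reagents that add atoms: water, O
Why: Acid hydrolysis of the enecarbamate (C-protonation to an N-acyliminium ion, addition of water, loss of carbamate 1) unmasks the aldehyde of the homoenolate unit, and no stereocentre is α to the new carbonyl.

**Step 6**
Reactants: 13 (3S,4R)-3,5,5-trimethyl-4-[(3S)-6-methyl-1-oxohept-6-en-3-yl]-3-(3-methylbut-2-en-1-yl)oxolan-2-one
Product: 14 (3S,4R)-4-[(5S)-2,8-dimethylnona-1,7-dien-5-yl]-3,5,5-trimethyl-3-(3-methylbut-2-en-1-yl)oxolan-2-one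
Conditions: i-PrPPh3I, n-BuLi, THF, 0 °C; then 13, −78 °C → rt
Reagents that add atoms: isopropyltriphenylphosphonium iodide, CC(C)[P+](c1ccccc1)(c1ccccc1)c1ccccc1.[I-]
Why: Wittig olefination with the unstabilised isopropylidene ylide turns CH2CHO into the prenyl group, while the hindered α-quaternary lactone carbonyl does not react and no centre can epimerise.

**Step 7**
Reactants: 14 (3S,4R)-4-[(5S)-2,8-dimethylnona-1,7-dien-5-yl]-3,5,5-trimethyl-3-(3-methylbut-2-en-1-yl)oxolan-2-one; 15 (3-bromophenoxy)(tert-butyl)dimethylsilane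
Product: 17 (2S,3R,4S)-1-{3-[(tert-butyldimethylsilyl)oxy]phenyl}-3-(2-hydroxypropan-2-yl)-2,7-dimethyl-2,4-bis(3-methylbut-2-en-1-yl)oct-7-en-1-one, via 3-silyloxyphenyllithium 16 (not isolated)
Conditions: 15 (1.6 equiv), n-BuLi (1.5 equiv), THF, −78 °C; then 14, −78 → −20 °C; H2O
Reagents that add atoms: none
Why: Bromine–lithium exchange gives the aryllithium, which adds once to the lactone carbonyl (ring-opening acylation; the lithium lactolate is stable cold and the α-quaternary ketone resists a second addition), leaving all stereocentres untouched; the product may sit partly as its cyclic hemiketal.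

**Step 8**
Reactants: 17 (2S,3R,4S)-1-{3-[(tert-butyldimethylsilyl)oxy]phenyl}-3-(2-hydroxypropan-2-yl)-2,7-dimethyl-2,4-bis(3-methylbut-2-en-1-yl)oct-7-en-1-one
Product: 19 (2S,3S,4S)-1-(3-hydroxyphenyl)-2,7-dimethyl-2,4-bis(3-methylbut-2-en-1-yl)-3-(prop-1-en-2-yl)oct-7-en-1-one, via silyl ether of the target 18 (not isolated)
Conditions: SOCl2 (3 equiv), pyridine (10 equiv), CH2Cl2, −30 → 0 °C; then MeOH, K2CO3 (excess), rt
Reagents that add atoms: none
Why: The chlorosulfite of the open-chain tertiary alcohol undergoes pyridine-mediated E2 elimination toward the six methyl hydrogens and not the buried C3–H (the alternative tetrasubstituted alkene would be severely strained), giving the isopropenyl group, and K2CO3/MeOH then cleaves the aryl silyl ether (base-mediated desilylation) of a product that has no epimerisable centre.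

**Compound list**
1 | tert-butyl (4-methoxyphenyl)carbamate | COc1ccc(NC(=O)OC(C)(C)C)cc1 | starting material
2 | 3-bromoprop-1-ene (allyl bromide) | C=CCBr | starting material
3 | tert-butyl (4-methoxyphenyl)(prop-2-en-1-yl)carbamate | C=CCN(C(=O)OC(C)(C)C)c1ccc(OC)cc1 | intermediate
4 | 2-methylhexa-1,5-diene | C=CCCC(C)=C | starting material
5 | tert-butyl (4-methoxyphenyl)[(2E)-6-methylhepta-2,6-dien-1-yl]carbamate | C=C(C)CC/C=C/CN(C(=O)OC(C)(C)C)c1ccc(OC)cc1 | intermediate
6 | 5,5-dimethylfuran-2(5H)-one | CC1(C)OC(=O)C=C1 | starting material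
7 | 1-bromo-3-methylbut-2-ene (prenyl bromide) | CC(C)=CCBr | starting material
8 | tert-butyl (4-methoxyphenyl)[(1S,2E)-1-lithio-6-methylhepta-2,6-dien-1-yl]carbamate as its sparteine complex (drawn C1-bound) | C=C(C)CC/C=C/[C@H]([Li])N(C(=O)OC(C)(C)C)c1ccc(OC)cc1 | intermediate (not isolated)
9 | lithium (4R)-4-[(1Z,3S)-1-{(tert-butoxycarbonyl)(4-methoxyphenyl)amino}-6-methylhepta-1,6-dien-3-yl]-5,5-dimethyl-4,5-dihydrofuran-2-olate | C=C(C)CC[C@@H](/C=C\N(C(=O)OC(C)(C)C)c2ccc(OC)cc2)[C@H]1C(C)(C)OC(O[Li])=C1 | intermediate (not isolated)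
10 | (3R,4R)-4-[(1Z,3S)-1-{(tert-butoxycarbonyl)(4-methoxyphenyl)amino}-6-methylhepta-1,6-dien-3-yl]-5,5-dimethyl-3-(3-methylbut-2-en-1-yl)oxolan-2-one | C=C(C)CC[C@@H](/C=C\N(C(=O)OC(C)(C)C)c2ccc(OC)cc2)[C@H]1C(C)(C)OC(=O)[C@@H]1CC=C(C)C | intermediate
11 | lithium (4R)-4-[(1Z,3S)-1-{(tert-butoxycarbonyl)(4-methoxyphenyl)amino}-6-methylhepta-1,6-dien-3-yl]-5,5-dimethyl-3-(3-methylbut-2-en-1-yl)-4,5-dihydrofuran-2-olate | C=C(C)CC[C@@H](/C=C\N(C(=O)OC(C)(C)C)c2ccc(OC)cc2)[C@H]1C(C)(C)OC(O[Li])=C1CC=C(C)C | intermediate (not isolated)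
12 | (3S,4R)-4-[(1Z,3S)-1-{(tert-butoxycarbonyl)(4-methoxyphenyl)amino}-6-methylhepta-1,6-dien-3-yl]-3,5,5-trimethyl-3-(3-methylbut-2-en-1-yl)oxolan-2-one | C=C(C)CC[C@@H](/C=C\N(C(=O)OC(C)(C)C)c2ccc(OC)cc2)[C@H]1C(C)(C)OC(=O)[C@@]1(C)CC=C(C)C | intermediate
13 | (3S,4R)-3,5,5-trimethyl-4-[(3S)-6-methyl-1-oxohept-6-en-3-yl]-3-(3-methylbut-2-en-1-yl)oxolan-2-one | C=C(C)CC[C@@H](CC=O)[C@H]1C(C)(C)OC(=O)[C@@]1(C)CC=C(C)C | intermediate
14 | (3S,4R)-4-[(5S)-2,8-dimethylnona-1,7-dien-5-yl]-3,5,5-trimethyl-3-(3-methylbut-2-en-1-yl)oxolan-2-one | C=C(C)CC[C@@H](CC=C(C)C)[C@H]1C(C)(C)OC(=O)[C@@]1(C)CC=C(C)C | intermediate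
15 | (3-bromophenoxy)(tert-butyl)dimethylsilane | CC(C)(C)[Si](C)(C)Oc1cccc(Br)c1 | starting material
16 | {3-[(tert-butyldimethylsilyl)oxy]phenyl}lithium | CC(C)(C)[Si](C)(C)Oc1cccc([Li])c1 | intermediate (not isolated)
17 | (2S,3R,4S)-1-{3-[(tert-butyldimethylsilyl)oxy]phenyl}-3-(2-hydroxypropan-2-yl)-2,7-dimethyl-2,4-bis(3-methylbut-2-en-1-yl)oct-7-en-1-one | C=C(C)CC[C@@H](CC=C(C)C)[C@@H](C(C)(C)O)[C@](C)(CC=C(C)C)C(=O)c1cccc(O[Si](C)(C)C(C)(C)C)c1 | intermediate
18 | (2S,3S,4S)-1-{3-[(tert-butyldimethylsilyl)oxy]phenyl}-2,7-dimethyl-2,4-bis(3-methylbut-2-en-1-yl)-3-(prop-1-en-2-yl)oct-7-en-1-one | C=C(C)CC[C@@H](CC=C(C)C)[C@@H](C(=C)C)[C@](C)(CC=C(C)C)C(=O)c1cccc(O[Si](C)(C)C(C)(C)C)c1 | intermediate (not isolated)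
19 | (2S,3S,4S)-1-(3-hydroxyphenyl)-2,7-dimethyl-2,4-bis(3-methylbut-2-en-1-yl)-3-(prop-1-en-2-yl)oct-7-en-1-one | C=C(C)CC[C@@H](CC=C(C)C)[C@@H](C(=C)C)[C@](C)(CC=C(C)C)C(=O)c1cccc(O)c1 | target

**Totals**
Total step count: 8. Longest linear sequence: 8 steps (1 → 3 → 5 → 10 → 12 → 13 → 14 → 17 → 19).

**Three steps most likely to fail**

Step 3. This is the weakest step, for three reasons:
- The β-carbon of 6 is neopentyl-like, so 1,2-addition or low conversion may compete.
- The simple diastereoselectivity (C3 against C4 of the target) rests on a transition-state argument, not on a precedent for this acceptor.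
- The facial sense of the sparteine complex has to be assigned by a test reaction.

Fallback, from compound 5 (lithiated as 8) back to compound 18: the acceptor is changed to the chiral-pool butenolide (S)-5-methylfuran-2(5H)-one (C[C@@H]1OC(=O)C=C1). It is less hindered, and its C5 methyl group makes the nucleophile add anti, so the lactone β-centre is set by the substrate and only the side-chain centre by sparteine. The same addition with prenyl bromide trapping gives (3R,4R,5S)-4-[(1Z,3S)-1-{(tert-butoxycarbonyl)(4-methoxyphenyl)amino}-6-methylhepta-1,6-dien-3-yl]-5-methyl-3-(3-methylbut-2-en-1-yl)oxolan-2-one F1. LiN(i-Pr)2 and MeI give the quaternary lactone (3S,4R,5S)-4-[(1Z,3S)-1-{(tert-butoxycarbonyl)(4-methoxyphenyl)amino}-6-methylhepta-1,6-dien-3-yl]-3,5-dimethyl-3-(3-methylbut-2-en-1-yl)oxolan-2-one F2. Aqueous HCl gives the aldehyde (3S,4R,5S)-3,5-dimethyl-4-[(3S)-6-methyl-1-oxohept-6-en-3-yl]-3-(3-methylbut-2-en-1-yl)oxolan-2-one F3, and the isopropylidene Wittig reaction gives (3S,4R,5S)-4-[(5S)-2,8-dimethylnona-1,7-dien-5-yl]-3,5-dimethyl-3-(3-methylbut-2-en-1-yl)oxolan-2-one F4. Aryllithium 16 opens it to the keto alcohol (2S,3R,4S)-1-{3-[(tert-butyldimethylsilyl)oxy]phenyl}-3-[(1S)-1-hydroxyethyl]-2,7-dimethyl-2,4-bis(3-methylbut-2-en-1-yl)oct-7-en-1-one F5. Dess–Martin periodinane gives the 1,4-diketone (2S,3R,4S)-3-acetyl-1-{3-[(tert-butyldimethylsilyl)oxy]phenyl}-2,7-dimethyl-2,4-bis(3-methylbut-2-en-1-yl)oct-7-en-1-one F6. Ph3P=CH2 (from Ph3PCH3Br and KOt-Bu) methylenates only the unhindered methyl ketone and gives 18, which is desilylated as in step 8. This costs two more steps but removes both the hindered addition and the dehydration.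

Step 7. The lactone carbonyl of 14 sits between a quaternary carbon and a gem-dimethyl-bearing ring oxygen, so addition of 16 may be too slow.

Fallback, from compound 14 back to compound 17: i-Bu2AlH in CH2Cl2 at −78 °C reduces 14 to the lactol (3S,4R)-4-[(5S)-2,8-dimethylnona-1,7-dien-5-yl]-3,5,5-trimethyl-3-(3-methylbut-2-en-1-yl)oxolan-2-ol F7. Its open aldehyde form takes up 16 (2.2 equiv) far more readily and gives the diol (2S,3R,4S)-1-{3-[(tert-butyldimethylsilyl)oxy]phenyl}-3-(2-hydroxypropan-2-yl)-2,7-dimethyl-2,4-bis(3-methylbut-2-en-1-yl)oct-7-en-1-ol F8 as a carbinol mixture. Dess–Martin periodinane oxidises only the secondary benzylic alcohol and gives 17.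

Step 8. Two things can go wrong: 17 may sit largely as the cyclic hemiketal, and the ketone oxygen can trap an ionising tertiary centre, giving recovered material or the tetrasubstituted alkene.

Fallback, from compound 17 back to compound 18: the dehydration is replaced by a concerted thermal syn-elimination. KH, CS2 and then MeI trap the open-chain tertiary alkoxide as the xanthate O-[(3R,4S)-3-[(2S)-1-{3-[(tert-butyldimethylsilyl)oxy]phenyl}-2,5-dimethyl-1-oxohex-4-en-2-yl]-2,7-dimethyl-4-(3-methylbut-2-en-1-yl)oct-7-en-2-yl] S-methyl carbonodithioate F9. Warming in toluene (Chugaev elimination) passes through a cyclic transition state that can only reach the methyl hydrogens and gives 18, which is desilylated with K2CO3 in MeOH.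

**Further compounds**
F1 | step 3 | (3R,4R,5S)-4-[(1Z,3S)-1-{(tert-butoxycarbonyl)(4-methoxyphenyl)amino}-6-methylhepta-1,6-dien-3-yl]-5-methyl-3-(3-methylbut-2-en-1-yl)oxolan-2-one | C=C(C)CC[C@@H](/C=C\N(C(=O)OC(C)(C)C)c2ccc(OC)cc2)[C@H]1[C@H](C)OC(=O)[C@@H]1CC=C(C)C
F2 | step 3 | (3S,4R,5S)-4-[(1Z,3S)-1-{(tert-butoxycarbonyl)(4-methoxyphenyl)amino}-6-methylhepta-1,6-dien-3-yl]-3,5-dimethyl-3-(3-methylbut-2-en-1-yl)oxolan-2-one | C=C(C)CC[C@@H](/C=C\N(C(=O)OC(C)(C)C)c2ccc(OC)cc2)[C@H]1[C@H](C)OC(=O)[C@@]1(C)CC=C(C)C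
F3 | step 3 | (3S,4R,5S)-3,5-dimethyl-4-[(3S)-6-methyl-1-oxohept-6-en-3-yl]-3-(3-methylbut-2-en-1-yl)oxolan-2-one | C=C(C)CC[C@@H](CC=O)[C@H]1[C@H](C)OC(=O)[C@@]1(C)CC=C(C)C
F4 | step 3 | (3S,4R,5S)-4-[(5S)-2,8-dimethylnona-1,7-dien-5-yl]-3,5-dimethyl-3-(3-methylbut-2-en-1-yl)oxolan-2-one | C=C(C)CC[C@@H](CC=C(C)C)[C@H]1[C@H](C)OC(=O)[C@@]1(C)CC=C(C)C
F5 | step 3 | (2S,3R,4S)-1-{3-[(tert-butyldimethylsilyl)oxy]phenyl}-3-[(1S)-1-hydroxyethyl]-2,7-dimethyl-2,4-bis(3-methylbut-2-en-1-yl)oct-7-en-1-one | C=C(C)CC[C@@H](CC=C(C)C)[C@@H]([C@H](C)O)[C@](C)(CC=C(C)C)C(=O)c1cccc(O[Si](C)(C)C(C)(C)C)c1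
F6 | step 3 | (2S,3R,4S)-3-acetyl-1-{3-[(tert-butyldimethylsilyl)oxy]phenyl}-2,7-dimethyl-2,4-bis(3-methylbut-2-en-1-yl)oct-7-en-1-one | C=C(C)CC[C@@H](CC=C(C)C)[C@@H](C(C)=O)[C@](C)(CC=C(C)C)C(=O)c1cccc(O[Si](C)(C)C(C)(C)C)c1
F7 | step 7 | (3S,4R)-4-[(5S)-2,8-dimethylnona-1,7-dien-5-yl]-3,5,5-trimethyl-3-(3-methylbut-2-en-1-yl)oxolan-2-ol (anomer mixture) | C=C(C)CC[C@@H](CC=C(C)C)[C@H]1C(C)(C)OC(O)[C@@]1(C)CC=C(C)C
F8 | step 7 | (2S,3R,4S)-1-{3-[(tert-butyldimethylsilyl)oxy]phenyl}-3-(2-hydroxypropan-2-yl)-2,7-dimethyl-2,4-bis(3-methylbut-2-en-1-yl)oct-7-en-1-ol (C1 epimer mixture) | C=C(C)CC[C@@H](CC=C(C)C)[C@@H](C(C)(C)O)[C@](C)(CC=C(C)C)C(O)c1cccc(O[Si](C)(C)C(C)(C)C)c1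
F9 | step 8 | O-[(3R,4S)-3-[(2S)-1-{3-[(tert-butyldimethylsilyl)oxy]phenyl}-2,5-dimethyl-1-oxohex-4-en-2-yl]-2,7-dimethyl-4-(3-methylbut-2-en-1-yl)oct-7-en-2-yl] S-methyl carbonodithioate | C=C(C)CC[C@@H](CC=C(C)C)[C@@H](C(C)(C)OC(=S)SC)[C@](C)(CC=C(C)C)C(=O)c1cccc(O[Si](C)(C)C(C)(C)C)c1
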